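**Plan**
1. Numbering: ring A is the benzo ring, ring B the pyranone (C1 carbonyl, O2, C3 pentyl, C4) and ring C the pentylresorcinol ring (C1' ether carbon, C2' and C4' hydroxylated, C6' pentyl-bearing). Retrosynthesis first opens ring B at the C1–O2 lactone bond and the C3–C4 bond (acylation of an o-toluamide methyl group), with the three phenols as methyl ethers.
2. Ring C is then taken back to its dihydro form, a 4-aryloxy-5-pentylcyclohexane-1,3-dione, and cut at C5'–C6' and C3'–C4'. C1' and C6' are ring neighbours, so they are the α- and β-carbons of a 3-aryloxynon-3-en-2-one; its acetyl group supplies C2'/C3' and dimethyl malonate supplies C4'/C5'.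
3. The enone is cut at C1'=C6' (Horner–Wadsworth–Emmons reaction with hexanal) and at C1'–O (O–H insertion of the ring A phenol into a rhodium carbenoid).
4. Forward order: ring A is bought as methyl orsellinate and made into a salicylamide; ring C is built on its phenol oxygen (steps 3–5) and aromatised (steps 6–7); ring B is closed last (steps 9–10); one BBr3 step frees the three phenols.
5. Stereochemistry: the target has no stereocentre; the two made in the annulation are racemic, need no control and vanish when ring C is aromatised.

Key step: step 5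

Remark: 1,3-dicarbonyl compounds are written as one tautomer and racemates as one enantiomer; the diazophosphonate 4 and N-methoxy-N-methylhexanamide 16 are taken as purchased materials.

**Step 1**
Reactants: 1 methyl orsellinate (methyl 2,4-dihydroxy-6-methylbenzoate)
Product: 2 methyl 2-hydroxy-4-methoxy-6-methylbenzoate
Conditions: MeI (1.1 equiv), K2CO3 (1.1 equiv), acetone, 25–40 °C
Reagents that add atoms: iodomethane, CI
Why: Williamson methylation under mild base should take the 4-hydroxyl only, because the 2-hydroxyl is tied up in a hydrogen bond to the ester carbonyl and is much less acidic and nucleophilic.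

**Step 2**
Reactants: 2 methyl 2-hydroxy-4-methoxy-6-methylbenzoate
Product: 3 N,N-diethyl-2-hydroxy-4-methoxy-6-methylbenzamide
Conditions: AlMe3 (3 equiv), Et2NH (3 equiv), toluene, 0 °C then 110 °C; 1 M HCl work-up
Reagents that add atoms: diethylamine, CCNCC
Why: Weinreb aminolysis with Me2AlNEt2 made in the flask should convert the ester into the tertiary amide, the aluminium phenoxide formed first chelating and activating the neighbouring carbonyl; the amide is chosen because, unlike an ester, it should not be attacked by the enolates of steps 4 and 5 (no Dieckmann closure to a benzofuranone) and it later directs the lateral lithiation.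

**Step 3**
Reactants: 3 N,N-diethyl-2-hydroxy-4-methoxy-6-methylbenzamide; 4 dimethyl (1-diazo-2-oxopropyl)phosphonate
Product: 5 dimethyl {1-[2-(diethylcarbamoyl)-5-methoxy-3-methylphenoxy]-2-oxopropyl}phosphonate (racemic)
Conditions: Rh2(OAc)4 (2 mol %), toluene, 80 °C, 4 added slowly
Reagents that add atoms: none
Why: Rhodium-carbenoid O–H insertion, in which the electrophilic acceptor-substituted carbenoid is trapped by the phenol oxygen (oxonium ylide, then proton shift), should form the C1'–O bond; the new stereocentre is racemic and is removed in step 4.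

**Step 4**
Reactants: 5 dimethyl {1-[2-(diethylcarbamoyl)-5-methoxy-3-methylphenoxy]-2-oxopropyl}phosphonate; 6 hexanal
Product: 8 N,N-diethyl-4-methoxy-6-methyl-2-{[(3Z)-2-oxonon-3-en-3-yl]oxy}benzamide, via sodium phosphonate enolate 7 (not isolated)
Conditions: NaH (1.1 equiv), THF, 0 °C; then 6, 0 → 25 °C; aq. NH4Cl
Reagents that add atoms: none
Why: Horner–Wadsworth–Emmons olefination of the stabilised phosphonate anion with an aliphatic aldehyde should give the α-aryloxy enone, mainly as the isomer with acetyl trans to the pentyl chain (Z by the sequence rule); the minor isomer can be carried along because both converge in step 5.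

**Step 5**
Reactants: 8 N,N-diethyl-4-methoxy-6-methyl-2-{[(3Z)-2-oxonon-3-en-3-yl]oxy}benzamide; 9 dimethyl malonate
Product: 11 methyl trans-5-[2-(diethylcarbamoyl)-5-methoxy-3-methylphenoxy]-2-hydroxy-4-oxo-6-pentylcyclohex-1-ene-1-carboxylate (racemic), via Michael adduct 10 (not isolated)
Conditions: NaOMe (1.3 equiv), 9 (1.2 equiv), MeOH, 65 °C; then 1 M HCl, 0 °C
Reagents that add atoms: none
Why: Proposed new method: Methoxide generates sodium dimethyl malonate, which should add 1,4 to the β-carbon of enone 8 (C5'–C6' bond) to give an α-aryloxy enolate that is protonated to 10; the acetyl methyl of 10 is then enolised and attacks one malonate ester (C3'–C4' bond) with loss of methoxide, and deprotonation of the resulting β-dicarbonyl system to a stable enolate pulls the earlier equilibria forward. The closest known reaction is the annulation of non-3-en-2-one with dimethyl malonate under the same conditions, the standard entry to 5-pentylcyclohexane-1,3-diones; an α-aryloxy enone has not been used as the acceptor, but aryloxy is only a weak π-donor and an inductive acceptor that stabilises the intermediate enolate, so the conjugate addition should stay feasible. Ring C closes by a 6-(enolendo)-exo-trig Claisen condensation. The stereocentre at C6' arises in the Michael addition without control (racemate), and the one at C1', α to the C2' ketone, should equilibrate under base to the trans arrangement with both substituents equatorial; neither matters, since both vanish in step 7. The step needs the enolates to choose the malonate ester and the ring to close in one sense only: the hindered tertiary amide of ring A is inert to enolate attack, the enone has a single β-carbon, and only the acetyl methyl can reach an ester carbonyl through a six-membered transition state.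

**Step 6**
Reactants: 11 methyl trans-5-[2-(diethylcarbamoyl)-5-methoxy-3-methylphenoxy]-2-hydroxy-4-oxo-6-pentylcyclohex-1-ene-1-carboxylate
Product: 13 N,N-diethyl-2-[(trans-2,4-dioxo-6-pentylcyclohexyl)oxy]-4-methoxy-6-methylbenzamide (racemic), via β-keto acid 12 (not isolated)
Conditions: 2 M NaOH, H2O/MeOH, 80 °C; then HCl to pH 1, 80 °C
Reagents that add atoms: none
Why: Ester saponification followed by acidification should give the β-keto acid 12, which loses CO2 on warming through the usual cyclic transition state, while the di-ortho-substituted N,N-diethylbenzamide resists hydroxide.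

**Step 7**
Reactants: 13 N,N-diethyl-2-[(trans-2,4-dioxo-6-pentylcyclohexyl)oxy]-4-methoxy-6-methylbenzamide
Product: 14 N,N-diethyl-2-(2,4-dihydroxy-6-pentylphenoxy)-4-methoxy-6-methylbenzamide
Conditions: I2 (20 mol %), DMSO, 80 °C
Reagents that add atoms: none
Why: Iodine-catalysed oxidative aromatisation, a dehydrogenation known for 5-alkylcyclohexane-1,3-diones, should proceed by α-iodination of the dione enol, loss of HI and tautomerisation to the resorcinol, with DMSO reoxidising HI to I2; both stereocentres disappear here.

**Step 8**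
Reactants: 14 N,N-diethyl-2-(2,4-dihydroxy-6-pentylphenoxy)-4-methoxy-6-methylbenzamide
Product: 15 N,N-diethyl-2-(2,4-dimethoxy-6-pentylphenoxy)-4-methoxy-6-methylbenzamide
Conditions: MeI (3 equiv), K2CO3 (3 equiv), DMF, 25 °C
Reagents that add atoms: iodomethane, CI
Why: Williamson methylation of both phenols should give ethers that tolerate the strong base of step 9 and leave together with the ring A methyl ether in step 11.

**Step 9**
Reactants: 15 N,N-diethyl-2-(2,4-dimethoxy-6-pentylphenoxy)-4-methoxy-6-methylbenzamide; 16 N-methoxy-N-methylhexanamide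
Product: 18 N,N-diethyl-2-(2,4-dimethoxy-6-pentylphenoxy)-4-methoxy-6-(2-oxoheptyl)benzamide, via benzylic lithium compound 17 (not isolated)
Conditions: LiN(iPr)2 (1.2 equiv), THF, −78 °C; then 16 (1.5 equiv), −78 → 0 °C; aq. NH4Cl
Reagents that add atoms: none
Why: Amide-directed lateral lithiation of the o-toluamide should give a benzylic organolithium that is acylated only once by the Weinreb amide, because the chelated tetrahedral adduct survives until the quench (C3–C4 bond of ring B); LiN(iPr)2 at −78 °C should not metalate the dimethoxyarene ring or the pentyl chain.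

**Step 10**
Reactants: 18 N,N-diethyl-2-(2,4-dimethoxy-6-pentylphenoxy)-4-methoxy-6-(2-oxoheptyl)benzamide
Product: 19 8-(2,4-dimethoxy-6-pentylphenoxy)-6-methoxy-3-pentyl-1H-isochromen-1-one
Conditions: AcOH, 118 °C
Reagents that add atoms: none
Why: Acid-promoted enol lactonisation, the standard conversion of 2-(2-oxoalkyl)-N,N-diethylbenzamides into 3-substituted isocoumarins, should close ring B by 6-exo-trig attack of the ketone enol oxygen on the protonated amide carbonyl with loss of diethylamine (C1–O2 bond).

**Step 11**
Reactants: 19 8-(2,4-dimethoxy-6-pentylphenoxy)-6-methoxy-3-pentyl-1H-isochromen-1-one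
Product: 20 8-(2,4-dihydroxy-6-pentylphenoxy)-6-hydroxy-3-pentyl-1H-isochromen-1-one
Conditions: BBr3 (8 equiv), CH2Cl2, −78 → 25 °C; then MeOH, H2O
Reagents that add atoms: none
Why: Lewis-acid ether cleavage with BBr3 should remove the three methyl groups by O-complexation and bromide attack at methyl, while the diaryl ether (no sp3 carbon to attack) and the lactone survive the mild aqueous work-up.

**Compound list**
1 | methyl orsellinate (methyl 2,4-dihydroxy-6-methylbenzoate) | COC(=O)c1c(C)cc(O)cc1O | starting material
2 | methyl 2-hydroxy-4-methoxy-6-methylbenzoate | COC(=O)c1c(C)cc(OC)cc1O | intermediate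
3 | N,N-diethyl-2-hydroxy-4-methoxy-6-methylbenzamide | CCN(CC)C(=O)c1c(C)cc(OC)cc1O | intermediate
4 | dimethyl (1-diazo-2-oxopropyl)phosphonate | COP(=O)(OC)C(=[N+]=[N-])C(C)=O | starting material
5 | dimethyl {1-[2-(diethylcarbamoyl)-5-methoxy-3-methylphenoxy]-2-oxopropyl}phosphonate (racemic) | CCN(CC)C(=O)c1c(C)cc(OC)cc1OC(C(C)=O)P(=O)(OC)OC | intermediate
6 | hexanal | CCCCCC=O | starting material
7 | sodium enolate of phosphonate 5 (not isolated) | [Na+].CC([O-])=C(Oc1cc(OC)cc(C)c1C(=O)N(CC)CC)P(=O)(OC)OC | intermediate
8 | N,N-diethyl-4-methoxy-6-methyl-2-{[(3Z)-2-oxonon-3-en-3-yl]oxy}benzamide | CCCCC/C=C(\Oc1cc(OC)cc(C)c1C(=O)N(CC)CC)C(C)=O | intermediate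
9 | dimethyl malonate | COC(=O)CC(=O)OC | starting material
10 | dimethyl 2-{3-[2-(diethylcarbamoyl)-5-methoxy-3-methylphenoxy]-2-oxononan-4-yl}propanedioate (Michael adduct, diastereomer mixture, not isolated) | CCCCCC(C(C(=O)OC)C(=O)OC)C(Oc1cc(OC)cc(C)c1C(=O)N(CC)CC)C(C)=O | intermediate
11 | methyl trans-5-[2-(diethylcarbamoyl)-5-methoxy-3-methylphenoxy]-2-hydroxy-4-oxo-6-pentylcyclohex-1-ene-1-carboxylate (racemic) | COC(=O)C1=C(O)CC(=O)[C@H](Oc2cc(OC)cc(C)c2C(=O)N(CC)CC)[C@H]1CCCCC | intermediate
12 | trans-5-[2-(diethylcarbamoyl)-5-methoxy-3-methylphenoxy]-2-hydroxy-4-oxo-6-pentylcyclohex-1-ene-1-carboxylic acid (racemic, not isolated) | OC(=O)C1=C(O)CC(=O)[C@H](Oc2cc(OC)cc(C)c2C(=O)N(CC)CC)[C@H]1CCCCC | intermediate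
13 | N,N-diethyl-2-[(trans-2,4-dioxo-6-pentylcyclohexyl)oxy]-4-methoxy-6-methylbenzamide (racemic) | O=C1CC(=O)[C@H](Oc2cc(OC)cc(C)c2C(=O)N(CC)CC)[C@@H](CCCCC)C1 | intermediate
14 | N,N-diethyl-2-(2,4-dihydroxy-6-pentylphenoxy)-4-methoxy-6-methylbenzamide | CCCCCc1cc(O)cc(O)c1Oc1cc(OC)cc(C)c1C(=O)N(CC)CC | intermediate
15 | N,N-diethyl-2-(2,4-dimethoxy-6-pentylphenoxy)-4-methoxy-6-methylbenzamide | CCCCCc1cc(OC)cc(OC)c1Oc1cc(OC)cc(C)c1C(=O)N(CC)CC | intermediate
16 | N-methoxy-N-methylhexanamide | CCCCCC(=O)N(C)OC | starting material
17 | {[2-(diethylcarbamoyl)-3-(2,4-dimethoxy-6-pentylphenoxy)-5-methoxyphenyl]methyl}lithium (not isolated) | [Li]Cc1cc(OC)cc(Oc2c(OC)cc(OC)cc2CCCCC)c1C(=O)N(CC)CC | intermediate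
18 | N,N-diethyl-2-(2,4-dimethoxy-6-pentylphenoxy)-4-methoxy-6-(2-oxoheptyl)benzamide | CCCCCC(=O)Cc1cc(OC)cc(Oc2c(OC)cc(OC)cc2CCCCC)c1C(=O)N(CC)CC | intermediate
19 | 8-(2,4-dimethoxy-6-pentylphenoxy)-6-methoxy-3-pentyl-1H-isochromen-1-one | CCCCCc1cc2cc(OC)cc(Oc3c(OC)cc(OC)cc3CCCCC)c2c(=O)o1 | intermediate
20 | 8-(2,4-dihydroxy-6-pentylphenoxy)-6-hydroxy-3-pentyl-1H-isochromen-1-one | CCCCCc1cc2cc(O)cc(Oc3c(O)cc(O)cc3CCCCC)c2c(=O)o1 | target

**Totals**
Total step count: 11. Longest linear sequence: 11 steps (1 → 20).

**Steps most likely to fail**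

Step 5. Conjugate addition to the α-oxygenated, β-alkylated enone may be slow or reversible. Methoxide addition, double-bond migration, or displacement of the aryloxide by the malonate carbanion (cyclopropane formation) could then outrun the Claisen closure. The fallback sets out from 3 and comes back at 15, bringing ring C in ready-made. Commercial 1,3-dimethoxy-5-pentylbenzene (CCCCCc1cc(OC)cc(OC)c1) would be iodinated ortho to the pentyl group (N-iodosuccinimide, cat. CF3CO2H, MeCN, 25 °C) to 2-iodo-1,5-dimethoxy-3-pentylbenzene F1. An Ullmann ether synthesis of F1 with phenol 3 (CuI, picolinic acid, K3PO4, DMSO, 100 °C) would then give 15 directly, and steps 9–11 follow unchanged.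

Step 7. Iodination of the electron-rich aromatic rings could compete with dehydrogenation and drain the catalytic iodine, leaving the oxidation incomplete. The fallback sets out from 11 and comes back at 14, oxidising before the ester is removed so that halogenation is steered to the carbon between the ester and the enolised ketone. Br2 (1 equiv) in DMF at 0 °C, then warming to 80 °C, should brominate that carbon and lose two HBr to give the aromatic ester methyl 3-[2-(diethylcarbamoyl)-5-methoxy-3-methylphenoxy]-4,6-dihydroxy-2-pentylbenzoate F2. Aqueous NaOH at reflux, then acidification with warming, should hydrolyse the ester and decarboxylate the resulting 2,4-dihydroxybenzoic acid to give 14.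

Step 2. Acyl substitution at the doubly ortho-substituted, chelated ester may stall, so that the aminolysis does not go to completion. The fallback sets out from 2 and comes back at 3, replacing direct aminolysis by an acid chloride route with the phenol masked:
- Benzyl bromide, K2CO3, DMF, 60 °C should give methyl 2-(benzyloxy)-4-methoxy-6-methylbenzoate F3.
- KOH in aqueous DMSO at 100 °C should give 2-(benzyloxy)-4-methoxy-6-methylbenzoic acid F4.
- (COCl)2 with cat. DMF in CH2Cl2 should give 2-(benzyloxy)-4-methoxy-6-methylbenzoyl chloride F5.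
- Et2NH (excess) in CH2Cl2 at 0 °C should give 2-(benzyloxy)-N,N-diethyl-4-methoxy-6-methylbenzamide F6.
- Hydrogenolysis (H2, Pd/C, EtOAc) should then free phenol 3.

**Further compounds**
F1 | step 5 | 2-iodo-1,5-dimethoxy-3-pentylbenzene | CCCCCc1cc(OC)cc(OC)c1I
F2 | step 7 | methyl 3-[2-(diethylcarbamoyl)-5-methoxy-3-methylphenoxy]-4,6-dihydroxy-2-pentylbenzoate | COC(=O)c1c(O)cc(O)c(Oc2cc(OC)cc(C)c2C(=O)N(CC)CC)c1CCCCC
F3 | step 2 | methyl 2-(benzyloxy)-4-methoxy-6-methylbenzoate | COC(=O)c1c(C)cc(OC)cc1OCc1ccccc1
F4 | step 2 | 2-(benzyloxy)-4-methoxy-6-methylbenzoic acid | OC(=O)c1c(C)cc(OC)cc1OCc1ccccc1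
F5 | step 2 | 2-(benzyloxy)-4-methoxy-6-methylbenzoyl chloride | ClC(=O)c1c(C)cc(OC)cc1OCc1ccccc1
F6 | step 2 | 2-(benzyloxy)-N,N-diethyl-4-methoxy-6-methylbenzamide | CCN(CC)C(=O)c1c(C)cc(OC)cc1OCc1ccccc1
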